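**Plan**

- Retrosynthesis: hydrogenolysis removes three benzylic aryl-ether protecting groups; the aryl ketone comes from a benzylic carbinol that is cut at the Cα–C(carbinol) bond (auxiliary aldol); the cis-dihydrobenzofuran is cut at C2–C3 (carbenoid C–H insertion); the two aryl C5–CH2 bonds (Pd enolate arylation) and the two phenol O–CH2Ar bonds lead back to 5,5'-dibromo-(+)-pinoresinol.
- Enabling feature: both guaiacyl rings of the furofuran carry at C5 an arylacetic α-carbon of the same configuration bearing CH2OH (open-chain Cα and ring C3). In the ring O1–C2–C3–C3a–C7a, C3 is therefore a disguised aryl(ester)carbene carbon, and C2–H is a benzylic C–H on the phenol oxygen O1, 1,5 to C3.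
- Forward order: furofuran taken intact from (+)-pinoresinol, then dibromide, bis(benzyl-type ether), one arylacetate, diazo ester, dihydrobenzofuran (last ring closed), second arylacetyl unit, aldol chain extension, ketone, deprotection.
- Stereochemistry: the four furofuran centres come from (+)-pinoresinol; C2 and C3 (cis, 2S,3S) from the chiral dirhodium carboxylate in the insertion; the open-chain α-centre (S) from an (R)-4-benzyloxazolidinone syn-aldol whose carbinol centre is then oxidised away.
- The C2 symmetry of the dibromide is broken once, by a mono-coupling run with excess dibromide and recycling.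

Key step: step 6

Remark 1: (+)-pinoresinol (7S,7'S,8R,8'R) is taken as a commercial starting material; its four stereocentres are those of the target's furofuran.
Remark 2: the SMILES is read as a 2,3-cis-dihydrobenzofuran (2S,3S), the kinetic and less stable isomer, so the ring is closed under kinetic control and never exposed to base or acid at the ester stage.
Notation: Ar = 4-(benzyloxy)-3-methoxyphenyl; ring A = the guaiacyl ring that becomes the dihydrobenzofuran; ring B = the guaiacyl ring that carries the keto chain; C5 = the ring carbon ortho to the phenolic oxygen.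

**Route**

Step 1
Reactants: 1 (+)-pinoresinol
Product: 2 5,5'-dibromo-(+)-pinoresinol
Conditions: NBS (2.05 equiv), iPr2NH (10 mol%), CH2Cl2–THF, −20 → 0 °C, dark
Reagents that add atoms: N-bromosuccinimide, O=C1CCC(=O)N1Br
Why: Electrophilic aromatic bromination; the free phenol is the strongest director and its para position is blocked, so bromine should enter ortho to OH (C5) on each ring, while low temperature and darkness avoid radical attack at the benzylic furofuran positions.

Step 2
Reactants: 3 [4-(benzyloxy)-3-methoxyphenyl]methanol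
Product: 4 1-(benzyloxy)-4-(bromomethyl)-2-methoxybenzene
Conditions: PBr3 (0.4 equiv), Et2O, 0 °C; used crude
Reagents that add atoms: phosphorus tribromide, BrP(Br)Br
Why: Standard conversion of a benzylic alcohol into the bromide via the phosphite ester; the electron-rich bromide is used at once.

Step 3
Reactants: 2 5,5'-dibromo-(+)-pinoresinol; 4 1-(benzyloxy)-4-(bromomethyl)-2-methoxybenzene
Product: 5 5,5'-dibromo-4,4'-bis-O-[4-(benzyloxy)-3-methoxybenzyl]-(+)-pinoresinol
Conditions: 4 (2.4 equiv), K2CO3 (4 equiv), DMF, rt → 40 °C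
Reagents that add atoms: none
Why: Williamson etherification of the acidic bromophenols with a reactive benzylic bromide; on ring A the new OCH2Ar group supplies the future C2 and its aryl group, and on ring B it serves as a hydrogenolysable phenol protecting group.

Step 4
Reactants: 5 5,5'-dibromo-4,4'-bis-O-[4-(benzyloxy)-3-methoxybenzyl]-(+)-pinoresinol
Product: 6 methyl 2-(ring A C5-yl)acetate (5 with one bromine replaced by CH2CO2Me)
Conditions: Zn dust, BrCH2CO2Me, THF, 40 °C (zinc reagent, 1 equiv); then 5 (2.5 equiv), Pd(dba)2 (5 mol%), P(tBu)3 (5 mol%), THF, rt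
Reagents that add atoms: methyl bromoacetate, COC(=O)CBr
Why: Pd-catalysed α-arylation of a Reformatsky reagent (Negishi-type coupling of a zinc ester enolate) under near-neutral conditions; 5 is C2-symmetric so either bromide gives the same product, and the excess of 5 should suppress double coupling (statistical desymmetrisation, unreacted 5 recycled).

Step 5
Reactants: 6 methyl 2-(ring A C5-yl)acetate
Product: 7 methyl 2-diazo-2-(ring A C5-yl)acetate
Conditions: 4-acetamidobenzenesulfonyl azide (1.3 equiv), DBU (1.5 equiv), MeCN, 0 °C → rt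
Reagents that add atoms: 4-acetamidobenzenesulfonyl azide, CC(=O)Nc1ccc(cc1)S(=O)(=O)N=[N+]=[N-]
Why: Regitz diazo transfer to the benzylic, ester-activated methylene, the usual entry to aryldiazoacetates.

Step 6
Reactants: 7 methyl 2-diazo-2-(ring A C5-yl)acetate
Product: 9 methyl (2S,3R)-cis-2-Ar-7-methoxy-2,3-dihydro-1-benzofuran-3-carboxylate built on ring A (ring B unchanged), via rhodium carbenoid 8 (not isolated)
Conditions: dirhodium tetrakis[N-phthaloyl-(R)-tert-leucinate] Rh2(R-PTTL)4 (2 mol%), toluene, −60 °C, slow addition of 7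
Reagents that add atoms: none
Why: Loss of N2 from 7 on the dirhodium tetracarboxylate should give the donor/acceptor carbenoid 8, whose carbon (the future C3) inserts into one of the two diastereotopic benzylic C–H bonds of the ArCH2–O group (the future C2) through a three-centre, hydride-transfer-like transition state in which the developing positive charge is stabilised by the ether oxygen and the electron-rich aryl ring. The closest known reaction type is the enantioselective intramolecular 1,5 C–H insertion of methyl 2-(2-benzyloxyphenyl)-2-diazoacetates to cis-2-aryl-2,3-dihydrobenzofuran-3-carboxylates with dirhodium N-phthaloyl amino-acid carboxylates, including substrates with a methoxy group beside the benzyloxy group. The dihydrobenzofuran closes by C2–C3 bond formation (1,5-insertion to a five-membered ring that already holds the C7a–O1 and O1–C2 bonds). C2 is set by catalyst-controlled choice between the diastereotopic hydrogens and C3 by the carbenoid face presented in the same concerted transition state, which places aryl and ester cis as the kinetic product; the furofuran centres are too remote to interfere, so the (R)-tert-leucinate catalyst is chosen as the enantiomer expected by analogy to give (2S,3R). The step needs site selectivity for this C–H bond over aromatic cycloaddition, carbene dimerisation and the remote furofuran C–H bonds, which the five-membered transition state, the double activation of that C–H bond and slow addition should secure, and it needs the cis ester to survive, which low temperature, neutral work-up and immediate reduction should secure.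

Step 7
Reactants: 9 methyl (2S,3R)-cis-2-Ar-7-methoxy-2,3-dihydro-1-benzofuran-3-carboxylate on ring A
Product: 10 [(2S,3S)-cis-2-Ar-7-methoxy-2,3-dihydro-1-benzofuran-3-yl]methanol on ring A
Conditions: iBu2AlH (3 equiv), CH2Cl2, −78 → −40 °C; aq. potassium sodium tartrate
Reagents that add atoms: none
Why: Low-temperature hydride reduction of the ester under non-basic conditions should leave the epimerisable C3–H untouched; C3 becomes (S) only through the change in CIP priority.

Step 8
Reactants: 10 [(2S,3S)-cis-2-Ar-7-methoxy-2,3-dihydro-1-benzofuran-3-yl]methanol on ring A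
Product: 11 acetate of 10
Conditions: Ac2O, pyridine, DMAP (cat.), CH2Cl2, 0 °C
Reagents that add atoms: acetic anhydride, CC(=O)OC(C)=O
Why: Acetylation masks the primary alcohol through the zinc-enolate coupling and the boron aldol, and the acetate is chosen so that the later LiBH4 step removes it without a separate operation.

Step 9
Reactants: 11 acetate of 10; 12 (R)-3-acetyl-4-benzyl-1,3-oxazolidin-2-one
Product: 15 (R)-4-benzyl-3-[2-(ring B C5-yl)acetyl]-1,3-oxazolidin-2-one, via lithium enolate 13 (not isolated), via chlorozinc enolate 14 (not isolated)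
Conditions: 12 (3 equiv), LiN(SiMe3)2, THF, −78 °C; ZnCl2, −78 °C → rt; then 11, Pd(dba)2 (5 mol%), P(tBu)3 (10 mol%), THF, rt → 50 °C
Reagents that add atoms: none
Why: Pd-catalysed α-arylation of a zinc amide-type enolate with the remaining aryl bromide, the reaction type known for zinc enolates of amides and enolates of N-acyl oxazolidinones; the weakly basic zinc enolate should tolerate the acetate and limit proton exchange with the more acidic product.

Step 10
Reactants: 15 (R)-4-benzyl-3-[2-(ring B C5-yl)acetyl]-1,3-oxazolidin-2-one; 16 4-(benzyloxy)-3-methoxybenzaldehyde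
Product: 18 (R)-4-benzyl-3-[(2R,3R)-3-Ar-3-hydroxy-2-(ring B C5-yl)propanoyl]-1,3-oxazolidin-2-one, via dibutylboron Z-enolate 17 (not isolated)
Conditions: Bu2BOTf (1.3 equiv), iPr2NEt (1.5 equiv), CH2Cl2, −78 → 0 °C; 16 (1.5 equiv), −78 → 0 °C; pH 7 buffer, MeOH, 30% H2O2, 0 °C
Reagents that add atoms: none
Why: Evans syn-aldol; the Z-boron enolate should add to the aldehyde through a closed chair transition state on the face away from the benzyl group of the (R)-auxiliary, setting the α-carbon (R here, S after the priority change on reduction) and the carbinol (R), of which only the α-centre is kept.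

Step 11
Reactants: 18 syn-aldol adduct
Product: 19 (1R,2S)-1-Ar-2-(ring B C5-yl)propane-1,3-diol carrying the free CH2OH on the dihydrobenzofuran
Conditions: LiBH4 (6 equiv), MeOH (6 equiv), THF, 0 °C → rt
Reagents that add atoms: none
Why: Reductive cleavage of the N-acyl oxazolidinone should release the primary alcohol and the auxiliary and reduce off the acetate in the same operation, with no stereocentre touched.

Step 12
Reactants: 19 triol
Product: 20 (S)-1-Ar-3-hydroxy-2-(ring B C5-yl)propan-1-one (tris-benzyl-type-protected target)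
Conditions: activated MnO2 (20 equiv), CH2Cl2, rt
Reagents that add atoms: none
Why: Activated MnO2 oxidises benzylic alcohols in preference to saturated primary ones under neutral heterogeneous conditions, so the aryl ketone should form without base reaching the now acidic α-stereocentre.

Step 13
Reactants: 20 protected ketone
Product: 21 target CNP0174045.1
Conditions: H2 (1 atm), 10% Pd/C, EtOAc–EtOH, rt, stopped at full debenzylation
Reagents that add atoms: none
Why: Neutral hydrogenolysis of the three primary benzylic aryl ethers (two O-benzyl groups and the ring B OCH2Ar ether, which ends as 2-methoxy-4-methylphenol) should be faster than cleavage of the secondary benzylic C–O bonds of the furofuran and dihydrobenzofuran or reduction of the electron-rich aryl ketone.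

**Compound list**

1 | (+)-pinoresinol; (1S,3aR,4S,6aR)-1,4-bis(4-hydroxy-3-methoxyphenyl)tetrahydro-1H,3H-furo[3,4-c]furan | COc1cc(ccc1O)[C@H]1OC[C@H]2[C@@H]1CO[C@@H]2c1ccc(O)c(OC)c1 | starting material
2 | 5,5'-dibromo-(+)-pinoresinol; both aryl groups 3-bromo-4-hydroxy-5-methoxyphenyl | COc1cc(cc(Br)c1O)[C@H]1OC[C@H]2[C@@H]1CO[C@@H]2c1cc(Br)c(O)c(OC)c1 | intermediate
3 | [4-(benzyloxy)-3-methoxyphenyl]methanol | COc1cc(CO)ccc1OCc1ccccc1 | starting material
4 | 1-(benzyloxy)-4-(bromomethyl)-2-methoxybenzene | COc1cc(CBr)ccc1OCc1ccccc1 | intermediate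
5 | 5,5'-dibromo-4,4'-bis-O-[4-(benzyloxy)-3-methoxybenzyl]-(+)-pinoresinol | COc1cc(cc(Br)c1OCc1ccc(OCc2ccccc2)c(OC)c1)[C@H]1OC[C@H]2[C@@H]1CO[C@@H]2c1cc(Br)c(OCc2ccc(OCc3ccccc3)c(OC)c2)c(OC)c1 | intermediate
6 | methyl 2-(ring A C5-yl)acetate; 5 with the ring A bromine replaced by CH2CO2Me | COc1cc(cc(Br)c1OCc1ccc(OCc2ccccc2)c(OC)c1)[C@H]1OC[C@H]2[C@@H]1CO[C@@H]2c1cc(CC(=O)OC)c(OCc2ccc(OCc3ccccc3)c(OC)c2)c(OC)c1 | intermediate
7 | methyl 2-diazo-2-(ring A C5-yl)acetate; diazo derivative of 6 | COc1cc(cc(Br)c1OCc1ccc(OCc2ccccc2)c(OC)c1)[C@H]1OC[C@H]2[C@@H]1CO[C@@H]2c1cc(C(=[N+]=[N-])C(=O)OC)c(OCc2ccc(OCc3ccccc3)c(OC)c2)c(OC)c1 | intermediate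
8 | rhodium carbenoid from 7 (dirhodium tetracarboxylate core written as [Rh]) | COc1cc(cc(Br)c1OCc1ccc(OCc2ccccc2)c(OC)c1)[C@H]1OC[C@H]2[C@@H]1CO[C@@H]2c1cc(C(=[Rh])C(=O)OC)c(OCc2ccc(OCc3ccccc3)c(OC)c2)c(OC)c1 | intermediate
9 | methyl (2S,3R)-cis-2-[4-(benzyloxy)-3-methoxyphenyl]-7-methoxy-5-(furofuranyl)-2,3-dihydro-1-benzofuran-3-carboxylate; ring B still carries Br and OCH2Ar | COc1cc(cc(Br)c1OCc1ccc(OCc2ccccc2)c(OC)c1)[C@H]1OC[C@H]2[C@@H]1CO[C@@H]2c1cc(OC)c2c(c1)[C@@H](C(=O)OC)[C@@H](c1ccc(OCc3ccccc3)c(OC)c1)O2 | intermediate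
10 | (2S,3S)-cis-3-(hydroxymethyl) analogue of 9 | COc1cc(cc(Br)c1OCc1ccc(OCc2ccccc2)c(OC)c1)[C@H]1OC[C@H]2[C@@H]1CO[C@@H]2c1cc(OC)c2c(c1)[C@@H](CO)[C@@H](c1ccc(OCc3ccccc3)c(OC)c1)O2 | intermediate
11 | acetate of 10 | COc1cc(cc(Br)c1OCc1ccc(OCc2ccccc2)c(OC)c1)[C@H]1OC[C@H]2[C@@H]1CO[C@@H]2c1cc(OC)c2c(c1)[C@@H](COC(C)=O)[C@@H](c1ccc(OCc3ccccc3)c(OC)c1)O2 | intermediate
12 | (R)-3-acetyl-4-benzyl-1,3-oxazolidin-2-one | CC(=O)N1[C@H](Cc2ccccc2)COC1=O | starting material
13 | lithium enolate of 12 | [Li]OC(=C)N1[C@H](Cc2ccccc2)COC1=O | intermediate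
14 | chlorozinc enolate of 12 | Cl[Zn]CC(=O)N1[C@H](Cc2ccccc2)COC1=O | intermediate
15 | (R)-4-benzyl-3-[2-(ring B C5-yl)acetyl]-1,3-oxazolidin-2-one; 11 with the ring B bromine replaced by the acyl-oxazolidinone CH2 | COc1cc(cc(CC(=O)N2[C@H](Cc3ccccc3)COC2=O)c1OCc1ccc(OCc2ccccc2)c(OC)c1)[C@H]1OC[C@H]2[C@@H]1CO[C@@H]2c1cc(OC)c2c(c1)[C@@H](COC(C)=O)[C@@H](c1ccc(OCc3ccccc3)c(OC)c1)O2 | intermediate
16 | 4-(benzyloxy)-3-methoxybenzaldehyde | COc1cc(C=O)ccc1OCc1ccccc1 | starting material
17 | dibutylboron Z-enolate of 15 | COc1cc(cc(\C=C(/OB(CCCC)CCCC)N2[C@H](Cc3ccccc3)COC2=O)c1OCc1ccc(OCc2ccccc2)c(OC)c1)[C@H]1OC[C@H]2[C@@H]1CO[C@@H]2c1cc(OC)c2c(c1)[C@@H](COC(C)=O)[C@@H](c1ccc(OCc3ccccc3)c(OC)c1)O2 | intermediate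
18 | syn-aldol adduct; (2R,3R)-3-Ar-3-hydroxy-2-(ring B C5-yl)propanoyl imide of (R)-4-benzyloxazolidinone | COc1cc(cc([C@@H](C(=O)N2[C@H](Cc3ccccc3)COC2=O)[C@@H](O)c2ccc(OCc3ccccc3)c(OC)c2)c1OCc1ccc(OCc2ccccc2)c(OC)c1)[C@H]1OC[C@H]2[C@@H]1CO[C@@H]2c1cc(OC)c2c(c1)[C@@H](COC(C)=O)[C@@H](c1ccc(OCc3ccccc3)c(OC)c1)O2 | intermediate
19 | triol; (1R,2S)-1-Ar-2-(ring B C5-yl)propane-1,3-diol with free CH2OH on the dihydrobenzofuran | COc1cc(cc([C@@H](CO)[C@@H](O)c2ccc(OCc3ccccc3)c(OC)c2)c1OCc1ccc(OCc2ccccc2)c(OC)c1)[C@H]1OC[C@H]2[C@@H]1CO[C@@H]2c1cc(OC)c2c(c1)[C@@H](CO)[C@@H](c1ccc(OCc3ccccc3)c(OC)c1)O2 | intermediate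
20 | protected ketone; (S)-1-Ar-3-hydroxy-2-(ring B C5-yl)propan-1-one | COc1cc(cc([C@@H](CO)C(=O)c2ccc(OCc3ccccc3)c(OC)c2)c1OCc1ccc(OCc2ccccc2)c(OC)c1)[C@H]1OC[C@H]2[C@@H]1CO[C@@H]2c1cc(OC)c2c(c1)[C@@H](CO)[C@@H](c1ccc(OCc3ccccc3)c(OC)c1)O2 | intermediate
21 | CNP0174045.1 | COc1cc(cc([C@@H](CO)C(=O)c2ccc(O)c(OC)c2)c1O)[C@H]1OC[C@H]2[C@@H]1CO[C@@H]2c1cc(OC)c2c(c1)[C@@H](CO)[C@@H](c1ccc(O)c(OC)c1)O2 | target

**Step count and risks**

Total step count: 13. Longest linear sequence: 12 (steps 1 and 3 to 13; step 2 is a one-step side branch).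

Steps most likely to fail:

1. Step 6. The risk is loss of the kinetic cis preference or of the discrimination between the diastereotopic hydrogens, because the methoxy group beside the ether turns the OCH2Ar group out of the ring plane, together with competing aromatic cycloaddition of the carbenoid into the electron-rich benzyl ring.

2. Step 9. The risk is proton transfer from the more acidic product to the zinc enolate and fragmentation of the acetyl imide enolate to ketene, either of which would stall the coupling. The fallback sets out from 11 and returns at 15, and it brings in the two-carbon acid as an allyl group. Stille coupling of 11 with allyltributylstannane (Pd(PPh3)4, toluene, 100 °C) would give the allylarene F1. Lemieux–Johnson cleavage (OsO4 cat., NaIO4, 2,6-lutidine, dioxane–H2O) would give the arylacetaldehyde F2. Pinnick oxidation (NaClO2, NaH2PO4, 2-methyl-2-butene) would give the arylacetic acid F3. Its pivaloyl mixed anhydride with lithiated (R)-4-benzyl-1,3-oxazolidin-2-one would give 15.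

3. Step 12. The risk is incomplete discrimination between the benzylic secondary hydroxyl and the two primary hydroxyls, and dehydration or retro-aldol loss of formaldehyde from the β-hydroxy ketone on the oxide surface. The fallback sets out from 19 and returns at 20. TBSCl (2.2 equiv) and imidazole in CH2Cl2 at 0 °C should silylate only the two primary hydroxyls to give the bis-silyl ether F4. Dess–Martin periodinane (NaHCO3, CH2Cl2) would give the ketone F5. HF·pyridine in THF at 0 °C would remove both silyl groups under mildly acidic conditions to give 20.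

**Further compounds**

F1 | step 9 | ring B C5-allyl analogue of 11 | COc1cc(cc(CC=C)c1OCc1ccc(OCc2ccccc2)c(OC)c1)[C@H]1OC[C@H]2[C@@H]1CO[C@@H]2c1cc(OC)c2c(c1)[C@@H](COC(C)=O)[C@@H](c1ccc(OCc3ccccc3)c(OC)c1)O2
F2 | step 9 | 2-(ring B C5-yl)acetaldehyde | COc1cc(cc(CC=O)c1OCc1ccc(OCc2ccccc2)c(OC)c1)[C@H]1OC[C@H]2[C@@H]1CO[C@@H]2c1cc(OC)c2c(c1)[C@@H](COC(C)=O)[C@@H](c1ccc(OCc3ccccc3)c(OC)c1)O2
F3 | step 9 | 2-(ring B C5-yl)acetic acid | COc1cc(cc(CC(=O)O)c1OCc1ccc(OCc2ccccc2)c(OC)c1)[C@H]1OC[C@H]2[C@@H]1CO[C@@H]2c1cc(OC)c2c(c1)[C@@H](COC(C)=O)[C@@H](c1ccc(OCc3ccccc3)c(OC)c1)O2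
F4 | step 12 | bis(tert-butyldimethylsilyl) ether of 19 at both primary hydroxyls | COc1cc(cc([C@@H](CO[Si](C)(C)C(C)(C)C)[C@@H](O)c2ccc(OCc3ccccc3)c(OC)c2)c1OCc1ccc(OCc2ccccc2)c(OC)c1)[C@H]1OC[C@H]2[C@@H]1CO[C@@H]2c1cc(OC)c2c(c1)[C@@H](CO[Si](C)(C)C(C)(C)C)[C@@H](c1ccc(OCc3ccccc3)c(OC)c1)O2
F5 | step 12 | bis(tert-butyldimethylsilyl) ether of 20 | COc1cc(cc([C@@H](CO[Si](C)(C)C(C)(C)C)C(=O)c2ccc(OCc3ccccc3)c(OC)c2)c1OCc1ccc(OCc2ccccc2)c(OC)c1)[C@H]1OC[C@H]2[C@@H]1CO[C@@H]2c1cc(OC)c2c(c1)[C@@H](CO[Si](C)(C)C(C)(C)C)[C@@H](c1ccc(OCc3ccccc3)c(OC)c1)O2
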